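**Plan**
- Retrosynthetic cuts: the quinone carbonyls go back to the two aryl OMe groups (last step); then the benzylic C1'–C2' bond together with the C3'–CH3 bond (one event); then C5'–C6' together with C7'–CH3 (alkenyl iodide plus homopropargylzinc); then the C13 alkyne back to the methyl ketone of (R)-α-ionone. Chain locants run C1' (benzylic) to C9' (on the cyclohexene ring).
- Forward order: (R)-α-ionone → conjugate reduction → ketone to terminal alkyne → methylalumination/iodination → homopropargylation → methylalumination/benzylation → oxidative demethylation. No ring is formed: the cyclohexene ring is bought, and the quinone ring is the 2,5-dimethoxyphenyl ring of the benzyl chloride.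
- Stereochemistry: the (R) centre at C1 of the cyclohexene ring comes from (R)-α-ionone and is not touched after step 1. Both E-alkenes come from syn-methylalumination of terminal alkynes followed by stereoretentive couplings.
- Enabling feature: each CH=C(CH3) unit of the chain (C2'=C3' and C6'=C7') is the retron of a terminal alkyne. In enyne 11 the terminal C≡C–H is the only π-bond that accepts Me–Al under Cp2ZrCl2; the ring C2=C3 and chain C6'=C7' alkenes are inert. The resulting C2'–Al bond is matched with the benzylic C–Cl bond on the dimethoxyphenyl ring.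

Key step: step 6

Assumption: (R)-(+)-α-ionone is bought as the single enantiomer (fermentation-derived material); its C1 stereocentre is the only source of chirality.

Step 1
Reactants: 1 (R)-(+)-α-ionone
Product: 3 (R)-dihydro-α-ionone = 4-[(1R)-2,6,6-trimethylcyclohex-2-en-1-yl]butan-2-one, via triethylsilyl enol ether 2 (not isolated)
Conditions: Et3SiH (1.2 equiv), RhCl(PPh3)3 (1 mol %), toluene, 50 °C; then K2CO3, MeOH, rt
Reagents that add atoms: none
Why: Rhodium-catalysed 1,4-hydrosilylation of the enone with a monohydrosilane should give the silyl enol ether, which methanolysis converts to the saturated ketone; the neutral conditions avoid γ-deprotonation at the doubly allylic C1–H, and the hindered trisubstituted ring alkene is inert.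

Step 2
Reactants: 3 (R)-dihydro-α-ionone
Product: 5 (R)-6-(but-3-yn-1-yl)-1,5,5-trimethylcyclohex-1-ene, via enol diethyl phosphate 4 (not isolated)
Conditions: LiN(i-Pr)2 (1.05 equiv), THF, −78 °C; ClP(O)(OEt)2, −78 °C → rt; then added to LiN(i-Pr)2 (2.3 equiv), THF, −78 °C → rt; aq. NH4Cl
Reagents that add atoms: none
Why: This is the Negishi methyl ketone to terminal alkyne protocol: kinetic deprotonation at the methyl group, O-phosphorylation, and β-elimination of phosphate by excess amide base, driven by formation of the lithium acetylide; the C1–H is now only singly allylic and is not deprotonated.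

Step 3
Reactants: 5 (R)-6-(but-3-yn-1-yl)-1,5,5-trimethylcyclohex-1-ene
Product: 7 (R)-6-[(E)-4-iodo-3-methylbut-3-en-1-yl]-1,5,5-trimethylcyclohex-1-ene, via alkenyl(dimethyl)alane 6 (not isolated)
Conditions: Me3Al (2 equiv), Cp2ZrCl2 (0.25 equiv), CH2Cl2, 0 °C → rt; then I2, THF, −30 → 0 °C
Reagents that add atoms: trimethylaluminium C[Al](C)C; iodine II
Why: Negishi zirconium-catalysed methylalumination adds Me and Al syn across the terminal alkyne with methyl on the internal carbon, and iodinolysis of the C–Al bond with retention should give the E-alkenyl iodide; the trisubstituted ring alkene does not carbometalate.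

Step 4
Reactants: 7 (R)-6-[(E)-4-iodo-3-methylbut-3-en-1-yl]-1,5,5-trimethylcyclohex-1-ene; 8 (4-bromobut-1-yn-1-yl)trimethylsilane
Product: 10 trimethyl[(E)-6-methyl-8-[(1R)-2,6,6-trimethylcyclohex-2-en-1-yl]oct-5-en-1-yn-1-yl]silane, via homopropargylzinc bromide 9 (not isolated)
Conditions: 8, Zn dust (BrCH2CH2Br/Me3SiCl-activated), LiCl, THF, 50 °C; then 7, Pd(PPh3)4 (5 mol %), THF, rt
Reagents that add atoms: none
Why: Negishi alkyl–alkenyl cross-coupling of a primary alkylzinc halide with an E-alkenyl iodide proceeds with retention of olefin geometry, and the silyl cap keeps the alkyne from reacting with zinc or palladium.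

Step 5
Reactants: 10 trimethyl[(E)-6-methyl-8-[(1R)-2,6,6-trimethylcyclohex-2-en-1-yl]oct-5-en-1-yn-1-yl]silane
Product: 11 (R)-1,5,5-trimethyl-6-[(E)-3-methyloct-3-en-7-yn-1-yl]cyclohex-1-ene
Conditions: K2CO3, MeOH, rt
Reagents that add atoms: none
Why: Base-mediated methanolysis of the alkynyl C–Si bond (protodesilylation) should free the terminal alkyne without touching the alkenes or the stereocentre.

Step 6
Reactants: 11 (R)-1,5,5-trimethyl-6-[(E)-3-methyloct-3-en-7-yn-1-yl]cyclohex-1-ene; 12 2,5-dimethoxybenzyl chloride = 2-(chloromethyl)-1,4-dimethoxybenzene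
Product: 14 2-[(2E,6E)-3,7-dimethyl-9-[(1R)-2,6,6-trimethylcyclohex-2-en-1-yl]nona-2,6-dien-1-yl]-1,4-dimethoxybenzene, via dienyl(dimethyl)alane 13 (not isolated)
Conditions: Me3Al (2 equiv), Cp2ZrCl2 (0.25 equiv), CH2Cl2, 0 °C → rt; volatiles removed, THF; 12, NiCl2(PPh3)2 (3 mol %)/n-BuLi (6 mol %), THF, 0 °C → rt
Reagents that add atoms: trimethylaluminium C[Al](C)C
Why: Cp2ZrCl2/Me3Al generates a cationic methylzirconocene that adds Me–Zr syn across the terminal alkyne of 11 with methyl at the internal carbon, and Zr-to-Al exchange gives the (E)-alkenylalane 13; zerovalent nickel (from NiCl2(PPh3)2 and n-BuLi) then inserts into the benzylic C–Cl bond of 12, the alkenyl group passes from aluminium to nickel, and reductive elimination forms the vinyl CH–benzylic CH2 bond. The closest known reaction type is the Negishi zirconium-catalysed carboalumination run in one flask with nickel- or palladium-catalysed cross-coupling of alkenylalanes with benzylic chlorides, the standard entry to polyprenylated arene and quinone side chains. No ring is closed and no stereocentre is formed; the new stereo-element is the E C2'=C3' alkene, fixed by the syn carbometalation and by transmetalation and reductive elimination with retention at the sp2 carbon. The step needs chemoselectivity for the alkyne over the ring C2=C3 and chain C6'=C7' alkenes (trisubstituted alkenes do not insert into Me–Zr), regioselectivity for terminal metalation (steric bias of a monosubstituted alkyne), alkenyl in preference to methyl transfer from aluminium (sp2 groups transmetalate faster), and cross- over homo-coupling of 12 (low-valent nickel kept catalytic, excess Me3Al stripped before the coupling). In one flask it should install the C3' methyl, the E-alkene and the masked quinone ring while the remote, non-acidic C1 stereocentre stays untouched.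

Step 7
Reactants: 14 2-[(2E,6E)-3,7-dimethyl-9-[(1R)-2,6,6-trimethylcyclohex-2-en-1-yl]nona-2,6-dien-1-yl]-1,4-dimethoxybenzene
Product: 15 2-[(2E,6E)-3,7-dimethyl-9-[(1R)-2,6,6-trimethylcyclohex-2-en-1-yl]nona-2,6-dien-1-yl]cyclohexa-2,5-diene-1,4-dione
Conditions: (NH4)2Ce(NO3)6 (2.5 equiv), MeCN/H2O (2:1), 0 °C, 14 added to the oxidant
Reagents that add atoms: water O
Why: Oxidative demethylation of a hydroquinone dimethyl ether: two one-electron oxidations by tetravalent cerium, with ipso attack of water on the arene radical cation and loss of methanol, should give the para-quinone, since the dimethoxyarene is oxidised at a much lower potential than the trisubstituted alkenes and adding 14 to excess oxidant at 0 °C keeps the radical cation from coupling with unreacted arene.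

**Compound list**
1 | (R)-(+)-α-ionone, (E)-4-[(1R)-2,6,6-trimethylcyclohex-2-en-1-yl]but-3-en-2-one | CC1=CCCC(C)(C)[C@H]1/C=C/C(C)=O | starting material
2 | triethyl{[4-[(1R)-2,6,6-trimethylcyclohex-2-en-1-yl]but-2-en-2-yl]oxy}silane (enol ether geometry not defined) | CC1=CCCC(C)(C)[C@H]1CC=C(C)O[Si](CC)(CC)CC | intermediate
3 | (R)-dihydro-α-ionone, 4-[(1R)-2,6,6-trimethylcyclohex-2-en-1-yl]butan-2-one | CC1=CCCC(C)(C)[C@H]1CCC(C)=O | intermediate
4 | diethyl 4-[(1R)-2,6,6-trimethylcyclohex-2-en-1-yl]but-1-en-2-yl phosphate | CC1=CCCC(C)(C)[C@H]1CCC(=C)OP(=O)(OCC)OCC | intermediate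
5 | (R)-6-(but-3-yn-1-yl)-1,5,5-trimethylcyclohex-1-ene | CC1=CCCC(C)(C)[C@H]1CCC#C | intermediate
6 | dimethyl[(E)-2-methyl-4-[(1R)-2,6,6-trimethylcyclohex-2-en-1-yl]but-1-en-1-yl]alane | CC1=CCCC(C)(C)[C@H]1CC/C(C)=C/[Al](C)C | intermediate
7 | (R)-6-[(E)-4-iodo-3-methylbut-3-en-1-yl]-1,5,5-trimethylcyclohex-1-ene | CC1=CCCC(C)(C)[C@H]1CC/C(C)=C/I | intermediate
8 | (4-bromobut-1-yn-1-yl)trimethylsilane | C[Si](C)(C)C#CCCBr | starting material
9 | [4-(trimethylsilyl)but-3-yn-1-yl]zinc bromide | C[Si](C)(C)C#CCC[Zn]Br | intermediate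
10 | trimethyl[(E)-6-methyl-8-[(1R)-2,6,6-trimethylcyclohex-2-en-1-yl]oct-5-en-1-yn-1-yl]silane | CC1=CCCC(C)(C)[C@H]1CC/C(C)=C/CCC#C[Si](C)(C)C | intermediate
11 | (R)-1,5,5-trimethyl-6-[(E)-3-methyloct-3-en-7-yn-1-yl]cyclohex-1-ene | CC1=CCCC(C)(C)[C@H]1CC/C(C)=C/CCC#C | intermediate
12 | 2,5-dimethoxybenzyl chloride, 2-(chloromethyl)-1,4-dimethoxybenzene | COc1ccc(OC)c(CCl)c1 | starting material
13 | dimethyl[(1E,5E)-2,6-dimethyl-8-[(1R)-2,6,6-trimethylcyclohex-2-en-1-yl]octa-1,5-dien-1-yl]alane | CC1=CCCC(C)(C)[C@H]1CC/C(C)=C/CC/C(C)=C/[Al](C)C | intermediate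
14 | 2-[(2E,6E)-3,7-dimethyl-9-[(1R)-2,6,6-trimethylcyclohex-2-en-1-yl]nona-2,6-dien-1-yl]-1,4-dimethoxybenzene | CC1=CCCC(C)(C)[C@H]1CC/C(C)=C/CC/C(C)=C/Cc1cc(OC)ccc1OC | intermediate
15 | 2-[(2E,6E)-3,7-dimethyl-9-[(1R)-2,6,6-trimethylcyclohex-2-en-1-yl]nona-2,6-dien-1-yl]cyclohexa-2,5-diene-1,4-dione | CC1=CCCC(C)(C)[C@H]1CC/C(C)=C/CC/C(C)=C/CC1=CC(=O)C=CC1=O | target

**Step count and risks**
Total step count: 7. Longest linear sequence: 7 steps (1 → 15); 8 and 12 are purchased.

Steps most likely to fail:

Step 6. The one-flask carboalumination/benzylation may suffer from slow transfer of the alkenyl group from aluminium to nickel, competing methyl transfer, or reductive homocoupling of the benzylic chloride; a minor regioisomeric alane would also be carried through unpurified. The fallback reverses the polarity of the union. Setting out from 11, alane 13 would be generated as before and quenched with I2 to give (R)-6-[(3E,7E)-8-iodo-3,7-dimethylocta-3,7-dien-1-yl]-1,5,5-trimethylcyclohex-1-ene F1, which can be purified. F1 would then be coupled under Pd(PPh3)4 catalysis in THF with 2,5-dimethoxybenzylzinc chloride F2, made from 12 with Zn dust and LiCl in THF. This Negishi coupling comes back to the route at 14.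

Step 7. Oxidative demethylation may be accompanied by dimerisation of the arene radical cation, by over-oxidation of the allylic and benzylic positions, or by acid-promoted cyclisation of the polyene while nitric acid builds up. The fallback separates oxidation from unmasking. Setting out from 14, constant-current anodic oxidation in methanolic KOH (undivided cell, carbon or platinum anode, 0 °C) should give the quinone bis(dimethyl ketal) 1-[(2E,6E)-3,7-dimethyl-9-[(1R)-2,6,6-trimethylcyclohex-2-en-1-yl]nona-2,6-dien-1-yl]-3,3,6,6-tetramethoxycyclohexa-1,4-diene F3 under basic conditions. Brief hydrolysis with dilute aqueous acetic acid in acetone would then release the quinone and come back to the route at 15.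

Step 4. Zinc insertion into the homopropargylic bromide may stall, or the alkylpalladium intermediate may undergo β-hydride elimination and protodemetalation, leaving reduced or homocoupled material. The fallback builds the same C5'–C6' region by allylic alkylation with a propargyl anion. Setting out from 7, iodine–lithium exchange (t-BuLi, Et2O, −78 °C) would give the alkenyllithium [(E)-2-methyl-4-[(1R)-2,6,6-trimethylcyclohex-2-en-1-yl]but-1-en-1-yl]lithium F4. Trapping with paraformaldehyde would give (E)-3-methyl-5-[(1R)-2,6,6-trimethylcyclohex-2-en-1-yl]pent-2-en-1-ol F5. An Appel reaction (CBr4, PPh3, CH2Cl2, 0 °C) would convert it to (R)-6-[(E)-5-bromo-3-methylpent-3-en-1-yl]-1,5,5-trimethylcyclohex-1-ene F6. Displacement of the bromide with [3-(trimethylsilyl)prop-2-yn-1-yl]lithium F7 (from 1-(trimethylsilyl)propyne and n-BuLi, THF, −78 °C) would come back to the route at 10.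

**Further compounds**
F1 | step 6 | (R)-6-[(3E,7E)-8-iodo-3,7-dimethylocta-3,7-dien-1-yl]-1,5,5-trimethylcyclohex-1-ene | CC1=CCCC(C)(C)[C@H]1CC/C(C)=C/CC/C(C)=C/I
F2 | step 6 | 2,5-dimethoxybenzylzinc chloride | COc1ccc(OC)c(C[Zn]Cl)c1
F3 | step 7 | 1-[(2E,6E)-3,7-dimethyl-9-[(1R)-2,6,6-trimethylcyclohex-2-en-1-yl]nona-2,6-dien-1-yl]-3,3,6,6-tetramethoxycyclohexa-1,4-diene | CC1=CCCC(C)(C)[C@H]1CC/C(C)=C/CC/C(C)=C/CC1=CC(OC)(OC)C=CC1(OC)OC
F4 | step 4 | [(E)-2-methyl-4-[(1R)-2,6,6-trimethylcyclohex-2-en-1-yl]but-1-en-1-yl]lithium | CC1=CCCC(C)(C)[C@H]1CC/C(C)=C/[Li]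
F5 | step 4 | (E)-3-methyl-5-[(1R)-2,6,6-trimethylcyclohex-2-en-1-yl]pent-2-en-1-ol | CC1=CCCC(C)(C)[C@H]1CC/C(C)=C/CO
F6 | step 4 | (R)-6-[(E)-5-bromo-3-methylpent-3-en-1-yl]-1,5,5-trimethylcyclohex-1-ene | CC1=CCCC(C)(C)[C@H]1CC/C(C)=C/CBr
F7 | step 4 | [3-(trimethylsilyl)prop-2-yn-1-yl]lithium | [Li]CC#C[Si](C)(C)C
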